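**Retrosynthetic overview**
1. Target 18 ⇒ O-methylation of spiro-trione 17 ⇒ photochemical 5-exo radical spirocyclisation of β-triketone 16. This step makes the C(spiro)–CH(iPr) bond, closes the cyclopentane and turns the prenyl end into the isopropyl group.
2. The triketone ring of 16 ⇒ crossed Claisen/Dieckmann condensation of the quaternary acetate 12 with keto ester 14.
3. The quaternary pinane C2 of 12 ⇒ Cu-catalysed 1,4-addition of homoprenyl-MgBr to enoate 8. The chain enters anti to the CMe2 bridge, so the acetate arm (the later spiro carbon) ends up syn to the bridge, as the target SMILES requires.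
4. 8 ⇒ HWE on (−)-nopinone 6 ⇒ (+)-β-pinene 4 ⇒ (+)-α-pinene 1. The bridgeheads in the target belong to the (1R,5R)-pinene series.
5. Ring order: pinane (bought) → six-membered triketone → cyclopentane (last, under light).

Assumption: (1R)-(+)-α-pinene of ≥97 % ee is used, and the enolisable compounds 15–17 are each drawn as one tautomer.

**Step 1**
Reactants: 1 (1R,5R)-(+)-α-pinene
Product: 4 (1R,5R)-(+)-β-pinene, via pinenylpotassium 2 (not isolated), via dimethyl pinenylboronate 3 (not isolated)
Conditions: n-BuLi, KOt-Bu, hexane, 25 °C; B(OMe)3, Et2O, −78 → 25 °C; HCl/Et2O; H2O, 25 °C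
Reagents that add atoms: none
Why: Schlosser-base allylic metalation at C10, borylation and SE2′ protonolysis of the allylboronate (H to C3, C=C moves to C2=C10) is the known contra-thermodynamic α→β-pinene isomerisation, and C1 and C5 are not touched.

**Step 2**
Reactants: 4 (+)-β-pinene
Product: 6 (1S,5R)-(−)-nopinone, via spiro ozonide 5 (not isolated)
Conditions: O3, CH2Cl2, −78 °C; Me2S, −78 → 25 °C
Reagents that add atoms: ozone, [O-][O+]=O
Why: Ozonolysis (Criegee mechanism) with reductive work-up cleaves the only C=C, and the α-stereocentre is a bridgehead that cannot epimerise.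

**Step 3**
Reactants: 6 (−)-nopinone; 7 trimethyl phosphonoacetate
Product: 8 methyl (E)-nopinylideneacetate (exocyclic C2=CH–CO2Me, ester cis to C3 and trans to bridgehead C1; bridgeheads as in 4)
Conditions: NaH, THF, 0 → 66 °C
Reagents that add atoms: trimethyl phosphonoacetate (7), COC(=O)CP(=O)(OC)OC
Why: In this Horner–Wadsworth–Emmons olefination the small stabilised anion adds even to the hindered ketone, the ester turns away from C1 (E), and any Z isomer converges in step 4.

**Step 4**
Reactants: 8 methyl (E)-nopinylideneacetate; 9 5-bromo-2-methylpent-2-ene (homoprenyl bromide)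
Product: 12 methyl 2-[2-(4-methylpent-3-enyl)-6,6-dimethylbicyclo[3.1.1]hept-2-yl]acetate (chain anti and CH2CO2Me syn to the CMe2 bridge), via homoprenylmagnesium bromide 10 (not isolated), via silyl ketene acetal 11 (not isolated)
Conditions: 9, Mg, THF; then 8, CuBr·SMe2 (10 mol %), TMSCl (2 equiv), DMPU, THF, −40 → 0 °C; 1 M HCl
Reagents that add atoms: 5-bromo-2-methylpent-2-ene (9), CC(C)=CCCBr
Why: In this Cu-catalysed, TMSCl-accelerated conjugate addition of a Grignard reagent the copper reagent attacks C2 from the face opposite the CMe2 bridge (the usual face for β-pinene-type exocyclic alkenes), which sets the quaternary C2 of the target.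

**Step 5**
Reactants: 13 methyl 3-oxopentanoate
Product: 14 methyl 2,2-dimethyl-3-oxopentanoate
Conditions: MeI (2.5 equiv), K2CO3, acetone, reflux
Reagents that add atoms: iodomethane, CI
Why: This is a double C-alkylation of an active methylene (β-keto ester alkylation) and creates no stereocentre.

**Step 6**
Reactants: 12 quaternary acetate; 14 methyl 2,2-dimethyl-3-oxopentanoate
Product: 16 3,5-dihydroxy-4,6,6-trimethyl-2-[2-(4-methylpent-3-enyl)-6,6-dimethylbicyclo[3.1.1]hept-2-yl]cyclohexa-2,4-dien-1-one (enol form of the 2-tert-alkyl-1,3,5-trione; ring syn to the CMe2 bridge), via open-chain triketo ester 15 (not isolated)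
Conditions: 14 (2.2 equiv), LDA (2.2 equiv), THF, −78 °C; 12, −78 → 25 °C; then LDA (2.5 equiv), −20 → 25 °C; 1 M HCl
Reagents that add atoms: methyl 2,2-dimethyl-3-oxopentanoate (14), CCC(=O)C(C)(C)C(=O)OC
Why: A crossed Claisen condensation at the only enolisable site of 14 is followed by Dieckmann closure through the 1,3-diketone dianion (Hauser–Harris type), is driven by formation of the strongly acidic trione, and neither forms nor endangers a stereocentre.

**Step 7**
Reactants: 16 2-tert-alkyl β-triketone
Product: 17 spiro-trione, identical to the target but with enol OH in place of OMe (isopropyl cis to the enone carbonyl and to pinane C3, trans to bridgehead C1)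
Conditions: 4CzIPN (2 mol %), 2,4,6-triisopropylbenzenethiol (10 mol %), 2,6-lutidine (20 mol %), degassed MeCN, 456 nm LEDs, 25 °C
Reagents that add atoms: none
Why: Proposed new method: a redox-neutral photoredox/thiol-HAT cycloisomerisation in which excited 4CzIPN oxidises the lutidinium enolate of 16 to the electrophilic C2 radical, which closes 5-exo-trig onto the CH end of the electron-rich prenyl alkene (helped by the quaternary neighbour), the tertiary radical takes H from ArSH to give the isopropyl group, and ArS• is reduced by 4CzIPN•− and reprotonated by substrate; in the chair-like Beckwith–Houk transition state the larger C2 substituent (bridgehead C1) sits pseudo-equatorial so the isopropyl ends trans to it, and the incoming =CMe2 avoids the out-of-plane methyls of the ring CMe2 so the isopropyl ends cis to the flat enone carbonyl, which fixes the spiro carbon; the closest known reaction types are Mn(OAc)3 oxidative radical cyclisation of β-dicarbonyls and photoredox/thiol anti-Markovnikov hydrofunctionalisation, neither shown for cyclic β-triketones or for building a spiro quaternary carbon next to a quaternary carbon.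

**Step 8**
Reactants: 17 spiro-trione
Product: 18 CNP0307059.1 (target)
Conditions: TMSCHN2 (1.2 equiv), PhMe/MeOH 4:1, 0 °C
Reagents that add atoms: (trimethylsilyl)diazomethane, C[Si](C)(C)C=[N+]=[N-]
Why: A diazoalkane O-methylates the vinylogous acid, and of the two enol oxygens only the one next to the ring CMe2 is accessible because the one next to the spiro carbon is screened by the cis isopropyl and the pinane, with no stereocentre touched.

**Compound list**
1 | (1R,5R)-(+)-α-pinene | CC1=CC[C@@H]2C[C@H]1C2(C)C | starting material
2 | pinenylpotassium (C10 allyl anion, not isolated) | [K+].[CH2-]C1=CC[C@@H]2C[C@H]1C2(C)C | intermediate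
3 | dimethyl (pin-2-en-10-yl)boronate (not isolated) | COB(OC)CC1=CC[C@@H]2C[C@H]1C2(C)C | intermediate
4 | (1R,5R)-(+)-β-pinene | C=C1CC[C@@H]2C[C@H]1C2(C)C | intermediate
5 | spiro 1,2,4-trioxolane of 4 (acetal carbon configuration irrelevant, not isolated) | C1OOC2(O1)CC[C@@H]3C[C@H]2C3(C)C | intermediate
6 | (1S,5R)-(−)-nopinone | O=C1CC[C@@H]2C[C@H]1C2(C)C | intermediate
7 | trimethyl phosphonoacetate | COC(=O)CP(=O)(OC)OC | starting material
8 | methyl (E)-nopinylideneacetate | COC(=O)/C=C1\CC[C@@H]2C[C@H]1C2(C)C | intermediate
9 | 5-bromo-2-methylpent-2-ene | CC(C)=CCCBr | starting material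
10 | homoprenylmagnesium bromide (not isolated) | CC(C)=CCC[Mg]Br | intermediate
11 | O-methyl O-TMS ketene acetal of 12 (not isolated) | COC(O[Si](C)(C)C)=C[C@@]1(CCC=C(C)C)CC[C@@H]2C[C@H]1C2(C)C | intermediate
12 | quaternary acetate (homoprenyl anti, CH2CO2Me syn to CMe2 bridge) | COC(=O)C[C@@]1(CCC=C(C)C)CC[C@@H]2C[C@H]1C2(C)C | intermediate
13 | methyl 3-oxopentanoate | CCC(=O)CC(=O)OC | starting material
14 | methyl 2,2-dimethyl-3-oxopentanoate | CCC(=O)C(C)(C)C(=O)OC | intermediate
15 | methyl 2,2,4-trimethyl-3,5-dioxo-6-(pinanyl)hexanoate (C4 labile, not isolated) | COC(=O)C(C)(C)C(=O)C(C)C(=O)C[C@@]1(CCC=C(C)C)CC[C@@H]2C[C@H]1C2(C)C | intermediate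
16 | 2-tert-alkyl β-triketone (bis-enol form) | CC1=C(O)C(C)(C)C(=O)C(=C1O)[C@@]1(CCC=C(C)C)CC[C@@H]2C[C@H]1C2(C)C | intermediate
17 | spiro-trione (enol form, O-desmethyl target) | OC1=C(C)C(=O)[C@@]2(C(=O)C1(C)C)[C@@H](C(C)C)CC[C@@]21CC[C@@H]2C[C@H]1C2(C)C | intermediate
18 | CNP0307059.1 | COC1=C(C)C(=O)[C@@]2(C(=O)C1(C)C)[C@@H](C(C)C)CC[C@@]21CC[C@@H]2C[C@H]1C2(C)C | target

**Step count**
Total steps: 8. Longest linear sequence: 7 (1 → 4 → 6 → 8 → 12 → 16 → 17 → 18).

**Three steps most likely to fail**

Step 7 (the new step). The closure makes a very crowded bond, so the C2 radical may be returned to 16 by the thiol faster than it cyclises. Autoxidation of the dienol and formation of the spiro/CH(iPr) diastereomer pair are also possible. The fallback sets out from 16. Mn(OAc)3·2H2O (2.2 equiv) and Cu(OAc)2 (1 equiv) in AcOH at 25–50 °C (Snider oxidative radical cyclisation) close the same bond, and Cu(II) oxidises the tertiary radical to the isopropenyl spiro-trione F6. H2 (1 atm) over Pd/C in EtOAc then saturates only the 1,1-disubstituted alkene, and the route is rejoined at 17.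

Step 6. The neopentyl-type ester 12 may acylate the hindered enolate too slowly. The open-chain compound may also stop at the O-cyclised pyrandione or undergo retro-Claisen cleavage. The fallback sets out from 12 and uses a different ring disconnection. MeNHOMe·HCl with i-PrMgCl gives the Weinreb amide F3, EtMgBr gives the ethyl ketone F4, and LDA/TMSCl gives the kinetic silyl enol ether F5. Effenberger-type double C-acylation of F5 with dimethylmalonyl dichloride (CH2Cl2, −20 → 25 °C, then KOH, BnEt3NCl) closes the trione ring, and the route is rejoined at 16.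

Step 4. The β,β-disubstituted enoate next to a bridgehead may be too unreactive, or it may undergo 1,2-addition. The fallback sets out from 6. Knoevenagel condensation with Meldrum's acid (TiCl4, pyridine, THF) gives the doubly activated alkylidene Meldrum's acid F1. Grignard reagent 10 adds to it without copper from the same open face to give the quaternary Meldrum's acid adduct F2. Heating F2 in MeOH/pyridine (methanolysis and decarboxylation) rejoins the route at 12.

**Further compounds**
F1 | step 4 | 5-(nopinylidene) Meldrum's acid | CC1(C)OC(=O)C(=C2CC[C@@H]3C[C@H]2C3(C)C)C(=O)O1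
F2 | step 4 | 5-[2-(4-methylpent-3-enyl)-6,6-dimethylbicyclo[3.1.1]hept-2-yl] Meldrum's acid (chain anti to CMe2 bridge) | CC1(C)OC(=O)C(C(=O)O1)[C@@]1(CCC=C(C)C)CC[C@@H]2C[C@H]1C2(C)C
F3 | step 6 | Weinreb amide of 12 | CON(C)C(=O)C[C@@]1(CCC=C(C)C)CC[C@@H]2C[C@H]1C2(C)C
F4 | step 6 | ethyl ketone from F3 | CCC(=O)C[C@@]1(CCC=C(C)C)CC[C@@H]2C[C@H]1C2(C)C
F5 | step 6 | kinetic TMS enol ether of F4 | CC=C(O[Si](C)(C)C)C[C@@]1(CCC=C(C)C)CC[C@@H]2C[C@H]1C2(C)C
F6 | step 7 | isopropenyl spiro-trione | OC1=C(C)C(=O)[C@@]2(C(=O)C1(C)C)[C@@H](C(C)=C)CC[C@@]21CC[C@@H]2C[C@H]1C2(C)C
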